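The whole route rests on disconnecting the four contiguous oxygenated carbons C5–C8 of the tetrahydrochromone ring back to the aromatic benzo ring of 2-(2-phenylethyl)chromone. One enzymatic operation, an arene dioxygenase cis-dihydroxylation across C7=C8, breaks the aromaticity, installs the C7–O and C8–O bonds on one face as a single enantiomer, and leaves C5=C6 as an alkene. That alkene is then epoxidised syn to the C7 hydroxyl, C8 is inverted by Mitsunobu esterification, and the 6-hydroxyl of a 7-O-allyl-protected 6,7-dihydroxychromone opens the epoxide at C5 with inversion. The precursor is the flat, unfunctionalised chromone, made in one pot from 2'-hydroxyacetophenone.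

Key step: step 2

Remark: chromone numbering (O1, C2, C3, C4, C4a, C5 to C8, C8a) is used throughout and doubly primed locants mark the aryl ether chromone unit; it is assumed that an oxygenase variant with the required site and face selectivity can be found, and allyl is chosen for the phenol so that the end game needs no hydrogenolysis next to the C5 aryl ether.

Step 1
Reactants: 1 2'-hydroxyacetophenone; 2 ethyl 3-phenylpropanoate
Product: 4 2-(2-phenylethyl)chromone, via 1-(2-hydroxyphenyl)-5-phenylpentane-1,3-dione 3 (not isolated)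
Conditions: NaH (3 equiv), THF, 0 °C to reflux; then MeOH, conc. HCl, 60 °C, same flask
Reagents that add atoms: none
Why: Claisen condensation of the ketone dianion with the ester gives the 1,3-diketone, and acid-catalysed cyclodehydration of this 2-hydroxyaryl diketone closes the pyranone ring; no stereocentre is formed.

Step 2
Reactants: 4 2-(2-phenylethyl)chromone
Product: 5 (7R,8R)-7,8-dihydroxy-7,8-dihydro-2-(2-phenylethyl)chromone (cis diol, C5=C6 retained)
Conditions: resting E. coli cells co-expressing a naphthalene dioxygenase variant (NahAaAbAcAd) and glucose dehydrogenase, D-glucose, air, phosphate buffer pH 7.2, 2% DMSO, 30 °C; EtOAc extraction with a trace of Et3N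
Reagents that add atoms: dioxygen, O=O
Why: Proposed new method: a Rieske-type non-heme iron arene dioxygenase binds O2 at its mononuclear divalent iron centre, takes two electrons from NADH through its reductase and ferredoxin, and transfers both oxygen atoms suprafacially to C7 and C8 of the bound arene, so that the two new C–O bonds lie on one face (cis) and C5=C6 is left as an alkene. The closest known reaction type is the dioxygenase cis-dihydroxylation of the carbocyclic ring of quinolines, 2-quinolones, benzofurans and naphthalene, which has not been shown on a chromone. No ring is closed. Both new stereocentres (C7 R, C8 R) are controlled by the enzyme active site, which fixes the orientation and the exposed face of the arene above the iron, the cis relationship following from delivery of one O2 molecule to one face. The step needs attack on C7=C8 instead of C5=C6 or the pendant phenyl ring, and one enantioface; the substrate helps through its planar, naphthalene-sized bicycle, the peri carbonyl that crowds C5=C6 and the flexible two-carbon tether that keeps the phenyl ring out of the flat binding slot, but the final choice of site and face has to be secured by screening wild-type and engineered oxygenase variants.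

Step 3
Reactants: 5 (7R,8R)-7,8-dihydroxy-7,8-dihydro-2-(2-phenylethyl)chromone
Product: 6 (5R,6S,7S,8R)-5,6-epoxy-7,8-dihydroxy-5,6,7,8-tetrahydro-2-(2-phenylethyl)chromone (oxirane oxygen cis to both hydroxyls)
Conditions: mCPBA (1.2 equiv), CH2Cl2/aq. phosphate buffer pH 8, 0 °C
Reagents that add atoms: mCPBA, O=C(OO)c1cccc(Cl)c1
Why: Hydroxyl-directed peracid epoxidation: the allylic C7 hydroxyl, seconded by the C8 hydroxyl on the same face, hydrogen-bonds the peracid so that oxygen should be delivered to C5=C6 from the face of the diol (C5 R, C6 S, oxirane cis to both hydroxyls), while the electron-poor pyranone double bonds stay untouched and the buffer protects the acid-labile dihydrodiol.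

Step 4
Reactants: 6 (5R,6S,7S,8R)-5,6-epoxy-7,8-dihydroxy-5,6,7,8-tetrahydro-2-(2-phenylethyl)chromone
Product: 7 (5R,6S,7R,8S)-5,6-epoxy-7-hydroxy-4-oxo-2-(2-phenylethyl)-5,6,7,8-tetrahydro-4H-chromen-8-yl 4-nitrobenzoate (ester trans to the C7 hydroxyl and to the oxirane)
Conditions: PPh3 (1.5 equiv), DIAD (1.5 equiv), 4-nitrobenzoic acid (1.5 equiv), THF, −20 °C to rt
Reagents that add atoms: 4-nitrobenzoic acid, O=C(O)c1ccc(cc1)[N+](=O)[O-]
Why: Mitsunobu reaction of a cis-1,2-diol: once the diene is gone only C8 is an allylic carbinol carbon (next to the pyranone C8a=C4a bond) while C7 is flanked by the oxirane carbon, so the carboxylate should displace the oxyphosphonium at C8 in SN2 fashion, inverting C8 to S and leaving the C7 hydroxyl and the oxirane (cis to O7, hence immune to Payne migration) intact.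

Step 5
Reactants: 8 2,4,5-trihydroxyacetophenone
Product: 9 1-[4-(allyloxy)-2,5-dihydroxyphenyl]ethanone
Conditions: allyl bromide (1.05 equiv), NaHCO3 (1.5 equiv), NaI (cat.), DMF, 40 °C, argon
Reagents that add atoms: allyl bromide, C=CCBr
Why: Williamson etherification: the C4 hydroxyl, para to the acetyl group, is the most acidic phenol and the one ionised by hydrogencarbonate (the C2 hydroxyl is chelated to the carbonyl, the C5 hydroxyl is a meta phenol), so mono-O-allylation should occur there.

Step 6
Reactants: 9 1-[4-(allyloxy)-2,5-dihydroxyphenyl]ethanone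
Product: 10 1-[4-(allyloxy)-2-hydroxy-5-(methoxymethoxy)phenyl]ethanone
Conditions: MOMCl (1.1 equiv), iPr2NEt (1.5 equiv), CH2Cl2, 0 °C, argon
Reagents that add atoms: chloromethyl methyl ether, COCCl
Why: O-alkylation with an alpha-chloro ether: the free C5 hydroxyl reacts while the C2 hydroxyl stays locked in its hydrogen bond to the ketone, which masks the oxidation-prone second phenol before the enolate chemistry.

Step 7
Reactants: 10 1-[4-(allyloxy)-2-hydroxy-5-(methoxymethoxy)phenyl]ethanone; 2 ethyl 3-phenylpropanoate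
Product: 12 7-(allyloxy)-6-hydroxy-2-(2-phenylethyl)chromone, via MOM-protected 1,3-diketone 11 (not isolated)
Conditions: NaH (3.5 equiv), THF, 0 °C to reflux; then MeOH, conc. HCl, 60 °C, same flask
Reagents that add atoms: none
Why: Claisen condensation then acid-catalysed cyclodehydration, the same chromone construction as in step 1; the acid also cleaves the MOM acetal while the allyl ether survives, so the 6-hydroxy-7-allyloxy pattern is delivered directly.

Step 8
Reactants: 7 (5R,6S,7R,8S)-5,6-epoxy-7-hydroxy-4-oxo-2-(2-phenylethyl)-5,6,7,8-tetrahydro-4H-chromen-8-yl 4-nitrobenzoate; 12 7-(allyloxy)-6-hydroxy-2-(2-phenylethyl)chromone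
Product: 14 (5S,6S,7R,8S)-5-{[7-(allyloxy)-4-oxo-2-(2-phenylethyl)-4H-chromen-6-yl]oxy}-6,7,8-trihydroxy-2-(2-phenylethyl)-5,6,7,8-tetrahydro-4H-chromen-4-one, via C8 4-nitrobenzoate of this aryl ether 13 (not isolated)
Conditions: 12 (1.5 equiv), Cs2CO3 (0.3 equiv), DMF, 50 °C; then MeOH, rt, same flask
Reagents that add atoms: none
Why: Base-catalysed SN2 opening of an epoxide by a phenoxide: C5 is the allylic oxirane carbon and lies away from the electron-withdrawing C7 oxygen, so the 6″-phenoxide should attack it from the face opposite the oxirane oxygen (inversion, C5 S; C6 keeps its oxygen, S), and carbonate-catalysed methanolysis then removes the nitrobenzoate without touching the aryl ether.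

Step 9
Reactants: 14 (5S,6S,7R,8S)-5-{[7-(allyloxy)-4-oxo-2-(2-phenylethyl)-4H-chromen-6-yl]oxy}-6,7,8-trihydroxy-2-(2-phenylethyl)-5,6,7,8-tetrahydro-4H-chromen-4-one
Product: 15 (5S,6S,7R,8S)-6,7,8-trihydroxy-5-{[7-hydroxy-4-oxo-2-(2-phenylethyl)-4H-chromen-6-yl]oxy}-2-(2-phenylethyl)-5,6,7,8-tetrahydro-4H-chromen-4-one (CNP0248258.1)
Conditions: Pd(PPh3)4 (5 mol %), morpholine (10 equiv), THF, rt, argon
Reagents that add atoms: none
Why: Tsuji–Trost deallylation: zerovalent palladium ionises the aryl allyl ether to a pi-allyl palladium complex that morpholine captures, freeing the C7″ phenol under near-neutral conditions that should leave the secondary C5 aryl ether, the triol and both pyranones untouched.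

Compound list
1 | 2'-hydroxyacetophenone | CC(=O)c1ccccc1O | starting material
2 | ethyl 3-phenylpropanoate | CCOC(=O)CCc1ccccc1 | starting material
3 | 1-(2-hydroxyphenyl)-5-phenylpentane-1,3-dione | O=C(CC(=O)CCc1ccccc1)c1ccccc1O | intermediate
4 | 2-(2-phenylethyl)chromone | O=c1cc(CCc2ccccc2)oc2ccccc12 | intermediate
5 | (7R,8R)-7,8-dihydroxy-7,8-dihydro-2-(2-phenylethyl)chromone (cis diol) | O=c1cc(CCc2ccccc2)oc2c1C=C[C@@H](O)[C@H]2O | intermediate
6 | (5R,6S,7S,8R)-5,6-epoxy-7,8-dihydroxy-5,6,7,8-tetrahydro-2-(2-phenylethyl)chromone | O=c1cc(CCc2ccccc2)oc2c1[C@H]1O[C@H]1[C@@H](O)[C@H]2O | intermediate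
7 | (5R,6S,7R,8S)-5,6-epoxy-7-hydroxy-4-oxo-2-(2-phenylethyl)-5,6,7,8-tetrahydro-4H-chromen-8-yl 4-nitrobenzoate | O=c1cc(CCc2ccccc2)oc2c1[C@H]1O[C@H]1[C@@H](O)[C@@H]2OC(=O)c1ccc(cc1)[N+](=O)[O-] | intermediate
8 | 2,4,5-trihydroxyacetophenone | CC(=O)c1cc(O)c(O)cc1O | starting material
9 | 1-[4-(allyloxy)-2,5-dihydroxyphenyl]ethanone | CC(=O)c1cc(O)c(OCC=C)cc1O | intermediate
10 | 1-[4-(allyloxy)-2-hydroxy-5-(methoxymethoxy)phenyl]ethanone | CC(=O)c1cc(OCOC)c(OCC=C)cc1O | intermediate
11 | 1-[4-(allyloxy)-2-hydroxy-5-(methoxymethoxy)phenyl]-5-phenylpentane-1,3-dione | O=C(CC(=O)CCc1ccccc1)c1cc(OCOC)c(OCC=C)cc1O | intermediate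
12 | 7-(allyloxy)-6-hydroxy-2-(2-phenylethyl)chromone | O=c1cc(CCc2ccccc2)oc2cc(OCC=C)c(O)cc12 | intermediate
13 | (5S,6S,7R,8S)-5-{[7-(allyloxy)-4-oxo-2-(2-phenylethyl)-4H-chromen-6-yl]oxy}-6,7-dihydroxy-4-oxo-2-(2-phenylethyl)-5,6,7,8-tetrahydro-4H-chromen-8-yl 4-nitrobenzoate | O=c1cc(CCc2ccccc2)oc2c1[C@H](Oc1cc3c(=O)cc(CCc4ccccc4)oc3cc1OCC=C)[C@@H](O)[C@@H](O)[C@@H]2OC(=O)c1ccc(cc1)[N+](=O)[O-] | intermediate
14 | (5S,6S,7R,8S)-5-{[7-(allyloxy)-4-oxo-2-(2-phenylethyl)-4H-chromen-6-yl]oxy}-6,7,8-trihydroxy-2-(2-phenylethyl)-5,6,7,8-tetrahydro-4H-chromen-4-one | O=c1cc(CCc2ccccc2)oc2c1[C@H](Oc1cc3c(=O)cc(CCc4ccccc4)oc3cc1OCC=C)[C@@H](O)[C@@H](O)[C@@H]2O | intermediate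
15 | (5S,6S,7R,8S)-6,7,8-trihydroxy-5-{[7-hydroxy-4-oxo-2-(2-phenylethyl)-4H-chromen-6-yl]oxy}-2-(2-phenylethyl)-5,6,7,8-tetrahydro-4H-chromen-4-one | O=c1cc(CCc2ccccc2)oc2c1[C@H](Oc1cc3c(=O)cc(CCc4ccccc4)oc3cc1O)[C@@H](O)[C@@H](O)[C@@H]2O | target

Total step count: 9. Longest linear sequence: 6 (steps 1, 2, 3, 4, 8, 9).

Steps most likely to fail

1. Step 2. The enzyme may oxygenate the wrong site (C5=C6, the pendant phenyl ring or a benzylic CH2), may deliver the other enantioface, may not turn the substrate over, or the diol may dehydrate to phenols during isolation.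

   The fallback is purely chemical; it sets out from 2 and comes back at 14. Purchased 2',3',4'-trihydroxyacetophenone is bis-protected (MOMCl, iPr2NEt) to 1-[2-hydroxy-3,4-bis(methoxymethoxy)phenyl]ethanone F1. Claisen condensation with 2 (NaH, THF) gives 1-[2-hydroxy-3,4-bis(methoxymethoxy)phenyl]-5-phenylpentane-1,3-dione F2, and HCl/MeOH cyclises and unmasks it to 7,8-dihydroxy-2-(2-phenylethyl)chromone F3. Oxidation with NaIO4 in aqueous THF gives the ortho-quinone 2-(2-phenylethyl)chromene-4,7,8-trione F4. Reduction with NaBH4 in EtOH under O2, the usual behaviour of arene ortho-quinones, should give racemic trans-7,8-dihydroxy-7,8-dihydro-2-(2-phenylethyl)chromone F5. Preparative HPLC on a chiral stationary phase then furnishes (7R,8S)-7,8-dihydroxy-7,8-dihydro-2-(2-phenylethyl)chromone F6. Buffered mCPBA, directed by the allylic C7 hydroxyl, should give (5R,6S,7S,8S)-5,6-epoxy-7,8-dihydroxy-5,6,7,8-tetrahydro-2-(2-phenylethyl)chromone F7. Phenol 12 opens F7 at C5 under the first-stage conditions of step 8 to give 14, so no C8 inversion is needed.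

2. Step 4. Esterification may proceed with retention through an acyloxyphosphonium pathway, displacement may occur at C7, the activated C8 oxygen may be lost by elimination with aromatisation, or the acid may open the oxirane.

   The fallback sets out from 6 and comes back at 7. SOCl2 and Et3N in CH2Cl2 at −20 °C convert the cis-diol symmetrically into the 7,8-cyclic sulfite of 6 F8 (mixture of epimers at sulfur). Cesium 4-nitrobenzoate in DMF at 50 °C should open it at the allylic C8 with inversion, and aqueous work-up releases the C7 sulfite half-ester to give 7. Regiocontrol then rests on the SN2 reactivity of C8, not on telling the two hydroxyls apart.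

3. Step 8. The phenoxide may act as a base on the vinylogously acidic C8–H and trigger elimination and aromatisation, the hindered oxirane may react sluggishly, or attack may stray to C6.

   The fallback sets out from 7 and comes back at 14, using an acid-mediated substitution steered by a participating neighbour instead of a basic SN2 opening. Ac2O with catalytic Sc(OTf)3 in CH2Cl2 at 0 °C opens the oxirane and acetylates O7, giving (5S,6R,7R,8S)-5,6,7-triacetoxy-4-oxo-2-(2-phenylethyl)-5,6,7,8-tetrahydro-4H-chromen-8-yl 4-nitrobenzoate F9. BF3·OEt2 and phenol 12 in CH2Cl2 at −20 °C ionise the C5 acetate; the C6 acetate bridges the cation on its own face, so the phenol should enter trans, as in aryl glycoside formation. This gives (5S,6R,7R,8S)-6,7-diacetoxy-5-{[7-(allyloxy)-4-oxo-2-(2-phenylethyl)-4H-chromen-6-yl]oxy}-4-oxo-2-(2-phenylethyl)-5,6,7,8-tetrahydro-4H-chromen-8-yl 4-nitrobenzoate F10. K2CO3 in MeOH then removes all three esters to give 14.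

Further compounds
F1 | step 2 | 1-[2-hydroxy-3,4-bis(methoxymethoxy)phenyl]ethanone | CC(=O)c1ccc(OCOC)c(OCOC)c1O
F2 | step 2 | 1-[2-hydroxy-3,4-bis(methoxymethoxy)phenyl]-5-phenylpentane-1,3-dione | O=C(CC(=O)CCc1ccccc1)c1ccc(OCOC)c(OCOC)c1O
F3 | step 2 | 7,8-dihydroxy-2-(2-phenylethyl)chromone | O=c1cc(CCc2ccccc2)oc2c(O)c(O)ccc12
F4 | step 2 | 2-(2-phenylethyl)chromene-4,7,8-trione | O=c1cc(CCc2ccccc2)oc2c1C=CC(=O)C2=O
F5 | step 2 | racemic trans-7,8-dihydroxy-7,8-dihydro-2-(2-phenylethyl)chromone | O=c1cc(CCc2ccccc2)oc2c1C=C[C@@H](O)[C@@H]2O.O=c1cc(CCc2ccccc2)oc2c1C=C[C@H](O)[C@H]2O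
F6 | step 2 | (7R,8S)-7,8-dihydroxy-7,8-dihydro-2-(2-phenylethyl)chromone | O=c1cc(CCc2ccccc2)oc2c1C=C[C@@H](O)[C@@H]2O
F7 | step 2 | (5R,6S,7S,8S)-5,6-epoxy-7,8-dihydroxy-5,6,7,8-tetrahydro-2-(2-phenylethyl)chromone | O=c1cc(CCc2ccccc2)oc2c1[C@H]1O[C@H]1[C@@H](O)[C@@H]2O
F8 | step 4 | 7,8-cyclic sulfite of 6 (epimers at sulfur) | O=c1cc(CCc2ccccc2)oc2c1[C@H]1O[C@H]1[C@@H](OS(=O)O3)[C@H]23
F9 | step 8 | (5S,6R,7R,8S)-5,6,7-triacetoxy-4-oxo-2-(2-phenylethyl)-5,6,7,8-tetrahydro-4H-chromen-8-yl 4-nitrobenzoate | O=c1cc(CCc2ccccc2)oc2c1[C@H](OC(C)=O)[C@@H](OC(C)=O)[C@@H](OC(C)=O)[C@@H]2OC(=O)c1ccc(cc1)[N+](=O)[O-]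
F10 | step 8 | (5S,6R,7R,8S)-6,7-diacetoxy-5-{[7-(allyloxy)-4-oxo-2-(2-phenylethyl)-4H-chromen-6-yl]oxy}-4-oxo-2-(2-phenylethyl)-5,6,7,8-tetrahydro-4H-chromen-8-yl 4-nitrobenzoate | O=c1cc(CCc2ccccc2)oc2c1[C@H](Oc1cc3c(=O)cc(CCc4ccccc4)oc3cc1OCC=C)[C@@H](OC(C)=O)[C@@H](OC(C)=O)[C@@H]2OC(=O)c1ccc(cc1)[N+](=O)[O-]
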